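I am about to repeat an earlier run of this flask, and before I read anything from it I want the one ratio worth watching.

substrate 0.020 M; gas phase 1.2 mM (held); time 2.5 d

    crystals ⇌ target, rate k1*(cs1 - [target]) while solid is left; crystals form when [target] > cs1 (cs1 = 0.78 mM, k1 = 2.7 h⁻¹)
    target ⇌ isomer of the product (K2 = 2.4, k2 = 0.020 h⁻¹)
    substrate + target → side product (k3 = 4.1 L mol⁻¹ h⁻¹)
    substrate + dissolved gas → target (k4 = 33 L mol⁻¹ h⁻¹)
    gas phase ⇌ dissolved gas, rate k5*(csat - [dissolved gas]) (k5 = 5.3 h⁻¹, csat = 1.2 mM)
    dissolved gas + target → over-reacted product (k6 = 4.6 L mol⁻¹ h⁻¹)

- a species is counted by the substrate in it: one side product counts as two
- amounts and yields of target count crystals too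
- given per volume of solution although it is solid: crystals
- at the start none of the gas is dissolved
- run time (flask): 2.5 d

- how much target and crystals together there is at 2.5 d, in percent of the substrate charged
- concentration of dissolved gas in solution at 30 h, in percent of saturation
- the change that raises the amount of target and crystals together at 2.5 d, in percent of the substrate charged most ("none" if none brings more than 2 percentage points) (cedar / alder / ash / birch / none)
- amount of target and crystals together at 2.5 d, in percent of the substrate charged, after birch

- cedar: doubling the dissolution coefficient of step 1, all else as stated
- alder: doubling the transfer coefficient of step 5, all else as stated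
- ash: doubling the solubility in step 1, all else as stated
- birch: doubling the saturation concentration of gas phase, all else as stated

Substrate leaves by two paths: with dissolved gas it gives target, and with target it gives side product. Both rates carry the substrate concentration, so their ratio contains neither that nor the time, and the two partners remain. In this flask the gas transfer coefficient 5.3 h⁻¹ is faster than the use of dissolved gas by the charge, 0.660 h⁻¹, so dissolved gas, none at the start, should soon stand near 88.9 % of saturation and climb as substrate falls. By my reckoning it stands at 96.3 % at 30 h. The charge is far above the solubility, so crystals form, and dissolving at 2.7 h⁻¹ is much faster than substrate turns over, so I take dissolved target as 0.78 mM while crystals last. With the partners at these values: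

split = (rate constant to target × saturation) / (rate constant to side product × solubility) = 33 L mol⁻¹ h⁻¹ × 1.2 mM / (4.1 L mol⁻¹ h⁻¹ × 0.78 mM) = 12.4

This split, the substrate going to target for each substrate going to side product, is a selectivity factor. Each side product also consumes one target and counts as two, so:

side product per substrate used = two / (split plus one) = 14.9 %

Taking dissolved gas at saturation and counting the path to target, I let substrate fall in a pseudo-first-order way at 0.0396 h⁻¹, so I reckon 9.29 % remains at 2.5 d. After subtracting the side product and the slow leaks to isomer and over-reacted product at the solubility, I expect:

y = 71.2 %

Doubling the gas saturation doubles the split, and doubling the solubility halves it, while the other two changes leave it as it is. So I choose birch, with 84.2 %.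

The forecast gives 69 %, 96.4 %, birch and 82 %, on the ground that “Doubling the gas saturation doubles the main rate and nearly finishes the substrate”. Its two yields lie below mine.

The simulation gives 70.1 %, 96.3 %, birch with a gain of 12 percentage points, and 82.1 %. So the forecast stands. What would have to change for y to leave that value is a setting: in this flask y moves by 5 points with the time down at 1.90 d or the substrate down at 0.00766 M, all else held.

At 0.604 d this flask sends substrate to target 9.9 times as fast as to side product, which is less than the split, and that ratio is the reading to watch. Its side product ends at 16.1 %, above the 13.7 % the split gives for the substrate used. The split contains no substrate concentration, so for the neighbour flask with 0.0050 M it again gives 13.8 % of side product. That neighbour flask computes to 13.0 %.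

(The numbers of this flask belong to no real substance; what happens was integrated by code.)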